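The biflavonoid is cut at the pyranone (ring C) of its flavone half. There, C4 is an aryl ketone carbon lodged between C4a of the 5,7-dioxygenated ring A and the C3=C2 unit that carries ring B, and O1 is bonded to C2. A palladium-catalysed carbonylative annulation therefore joins an ortho-iodophenol (ring A with O1), carbon monoxide (C4) and a terminal aryl alkyne (C2, C3, ring B) in one operation, forming C4a–C4, C4–C3 and O1–C2. The alkyne partner already holds the diaryl ether and a MOM-masked ortho-hydroxyacetophenone. From this the flavanone ring is built afterwards by chromone formation, enantioselective aryl addition and one global deprotection.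

Key step: step 7

Remark: the target is the (2S)-flavanone; the facial sense of the palladium/pyridine–oxazoline aryl addition is assigned by analogy with cyclic enones, so the (R)-ligand is specified, and the antipodal ligand would be used if a model run showed the opposite sense.

Step 1
Reactants: 1 3,5-bis(benzyloxy)phenol
Product: 2 3,5-bis(benzyloxy)-2-iodophenol
Conditions: NIS (1.0 equiv), CH2Cl2, −40 → 0 °C, dark
Reagents that add atoms: N-iodosuccinimide, O=C1CCC(=O)N1I
Why: Electrophilic aromatic iodination of an electron-rich phenol, in which the two equivalent carbons ortho to the hydroxyl are favoured statistically and sterically over C4 between the two benzyloxy groups, while one equivalent of NIS at low temperature limits di-iodination and any symmetric 4-iodo isomer is removed by chromatography.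

Step 2
Reactants: 3 syringaldehyde (4-hydroxy-3,5-dimethoxybenzaldehyde); 4 bis(4-bromophenyl)iodonium trifluoromethanesulfonate
Product: 5 4-(4-bromophenoxy)-3,5-dimethoxybenzaldehyde
Conditions: KOtBu, THF, 0 °C; then 4, 40 °C
Reagents that add atoms: none
Why: Metal-free O-arylation of a phenoxide by a symmetrical diaryliodonium salt (ligand coupling at trivalent iodine), a reaction type that accepts 2,6-disubstituted and electron-poor phenols and leaves the aldehyde and the aryl bromide untouched.

Step 3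
Reactants: 5 4-(4-bromophenoxy)-3,5-dimethoxybenzaldehyde
Product: 7 4-(4-bromophenoxy)-3,5-dimethoxyphenol, via aryl formate 6 (not isolated)
Conditions: mCPBA, CH2Cl2, 0 °C → rt; then K2CO3 (cat.), MeOH, rt
Reagents that add atoms: 3-chloroperoxybenzoic acid (mCPBA), OOC(=O)c1cccc(Cl)c1
Why: Baeyer–Villiger (Dakin-type) oxidation in which the oxygen-rich aryl group migrates to give the aryl formate, which mild methanolysis cleaves to the phenol without affecting the aryl bromide or the diaryl ether.

Step 4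
Reactants: 7 4-(4-bromophenoxy)-3,5-dimethoxyphenol
Product: 9 1-[3-(4-bromophenoxy)-6-hydroxy-2,4-dimethoxyphenyl]ethanone, via difluoroboron chelate 8 (not isolated)
Conditions: AcOH, BF3·OEt2, 85 °C; then aq. NaOAc, 60 °C
Reagents that add atoms: acetic acid, CC(=O)O
Why: Friedel–Crafts (Fries-type) C-acetylation under BF3, where the only open positions of the activated ring are the two equivalent carbons ortho to the hydroxyl, the bromophenoxy ring is far less nucleophilic, and capture of the product as its boron chelate prevents a second acylation.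

Step 5
Reactants: 9 1-[3-(4-bromophenoxy)-6-hydroxy-2,4-dimethoxyphenyl]ethanone
Product: 10 1-[3-(4-bromophenoxy)-2,4-dimethoxy-6-(methoxymethoxy)phenyl]ethanone
Conditions: NaH (1.1 equiv), DMF, 0 °C; MOMCl, 0 °C → rt
Reagents that add atoms: chloromethyl methyl ether (MOMCl), COCCl
Why: Williamson-type O-alkylation of the sodium phenoxide, with NaH chosen because the phenol is hydrogen-bonded to the ketone and one equivalent of base deprotonates the phenol in preference to the far less acidic methyl ketone.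

Step 6
Reactants: 10 1-[3-(4-bromophenoxy)-2,4-dimethoxy-6-(methoxymethoxy)phenyl]ethanone; 11 ethynyltrimethylsilane
Product: 13 1-[3-(4-ethynylphenoxy)-2,4-dimethoxy-6-(methoxymethoxy)phenyl]ethanone, via silylalkyne 12 (not isolated)
Conditions: PdCl2(PPh3)2 (cat.), CuI (cat.), Et3N, DMF, 75 °C, sealed; then K2CO3 (cat.), MeOH, rt
Reagents that add atoms: none
Why: Sonogashira coupling of the aryl bromide with a silyl-capped acetylene, which rules out double coupling, followed by methoxide-mediated protodesilylation, with ketone, MOM acetal and methyl ethers inert to both stages.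

Step 7
Reactants: 2 3,5-bis(benzyloxy)-2-iodophenol; 13 1-[3-(4-ethynylphenoxy)-2,4-dimethoxy-6-(methoxymethoxy)phenyl]ethanone; 14 carbon monoxide
Product: 17 1-[3-{4-[5,7-bis(benzyloxy)-4-oxo-4H-chromen-2-yl]phenoxy}-2,4-dimethoxy-6-(methoxymethoxy)phenyl]ethanone, via ortho-hydroxyaryl ynone 15 (not isolated), via diethylamino enone 16 (not isolated)
Conditions: PdCl2(PPh3)2 (5 mol %), CO (10 bar), Et2NH, DMF, 100 °C, no copper
Reagents that add atoms: none
Why: Zerovalent palladium, formed in situ from PdCl2(PPh3)2, inserts into the C–I bond of 2, CO inserts to give an aroylpalladium species, and coupling with the amine-activated alkyne 13 releases ynone 15 (new bonds C4a–C4 and C4–C3). Diethylamine adds to the ynone to give enaminone 16, whose phenolic oxygen attacks the amine-bearing carbon and expels the amine, forming O1–C2. The closest known reaction type is the carbonylative annulation of ortho-iodophenols with terminal arylacetylenes to flavones. The pyranone closes in a 6-endo addition–elimination mode on the enaminone, the secondary amine suppressing the 5-exo closure that would lead to an aurone. No stereocentre is created. The step needs carbonylative rather than direct alkynylation, which CO pressure and the absence of copper secure, and a single regiochemistry of ring A, which is fixed because iodine sits beside the only free hydroxyl; aryl ketone, MOM acetal, benzyl ethers and diaryl ether are inert.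

Step 8
Reactants: 17 1-[3-{4-[5,7-bis(benzyloxy)-4-oxo-4H-chromen-2-yl]phenoxy}-2,4-dimethoxy-6-(methoxymethoxy)phenyl]ethanone
Product: 20 5,7-bis(benzyloxy)-2-{4-[(5,7-dimethoxy-4-oxo-4H-chromen-6-yl)oxy]phenyl}-4H-chromen-4-one, via MOM-protected enaminone 18 (not isolated), via hydroxy enaminone 19 (not isolated)
Conditions: Me2NCH(OMe)2, toluene, 110 °C; concentrate; then 2 M HCl, MeOH/THF, 50 °C
Reagents that add atoms: N,N-dimethylformamide dimethyl acetal, COC(OC)N(C)C
Why: Enaminone route to chromones, in which the methyl ketone condenses with the formamide acetal while the phenol is still masked (no O-methylation), and acid then removes the MOM group so that the freed phenol displaces dimethylamine by 6-endo conjugate addition–elimination.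

Step 9
Reactants: 20 5,7-bis(benzyloxy)-2-{4-[(5,7-dimethoxy-4-oxo-4H-chromen-6-yl)oxy]phenyl}-4H-chromen-4-one; 21 4-(benzyloxy)phenylboronic acid
Product: 22 (2S)-2-[4-(benzyloxy)phenyl]-6-{4-[5,7-bis(benzyloxy)-4-oxo-4H-chromen-2-yl]phenoxy}-5,7-dimethoxy-2,3-dihydro-4H-chromen-4-one
Conditions: Pd(OCOCF3)2 (10 mol %), (R)-4-tert-butyl-2-(pyridin-2-yl)-4,5-dihydrooxazole (12 mol %), NH4PF6 (30 mol %), H2O (5 equiv), ClCH2CH2Cl, 60 °C
Reagents that add atoms: none
Why: Palladium-catalysed asymmetric conjugate addition of an arylboronic acid to a chromone (transmetalation, enantio-determining insertion of C2=C3 into the aryl–palladium bond, protonolysis of the palladium enolate), in which the tert-butyl group of the (R)-ligand shields one face of the bound enone and so sets C2 as S, while the fully substituted C2 of the flavone half is too hindered and too electron-rich to compete.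

Step 10
Reactants: 22 (2S)-2-[4-(benzyloxy)phenyl]-6-{4-[5,7-bis(benzyloxy)-4-oxo-4H-chromen-2-yl]phenoxy}-5,7-dimethoxy-2,3-dihydro-4H-chromen-4-one
Product: 23 (2S)-6-[4-(5,7-dihydroxy-4-oxo-4H-chromen-2-yl)phenoxy]-5-hydroxy-2-(4-hydroxyphenyl)-7-methoxy-2,3-dihydro-4H-chromen-4-one
Conditions: BCl3 (1 M in CH2Cl2, excess), C6HMe5, CH2Cl2, −78 → 0 °C; MeOH, then aq. NaHCO3
Reagents that add atoms: none
Why: Lewis-acid ether cleavage in which BCl3 removes the three benzyl groups (the benzyl cation being trapped by pentamethylbenzene so that the electron-rich rings are not C-benzylated) and, by chelation to the C4 carbonyl, only the peri 5-methyl ether of the flavanone, the non-chelated 7-methyl ether and the diaryl ether being retained and the low temperature protecting C2 from ring opening.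

Compound list
1 | 3,5-bis(benzyloxy)phenol | Oc1cc(OCc2ccccc2)cc(OCc2ccccc2)c1 | starting material
2 | 3,5-bis(benzyloxy)-2-iodophenol | Oc1cc(OCc2ccccc2)cc(OCc2ccccc2)c1I | intermediate
3 | syringaldehyde (4-hydroxy-3,5-dimethoxybenzaldehyde) | COc1cc(C=O)cc(OC)c1O | starting material
4 | bis(4-bromophenyl)iodonium trifluoromethanesulfonate | Brc1ccc([I+]c2ccc(Br)cc2)cc1.[O-]S(=O)(=O)C(F)(F)F | starting material
5 | 4-(4-bromophenoxy)-3,5-dimethoxybenzaldehyde | COc1cc(C=O)cc(OC)c1Oc1ccc(Br)cc1 | intermediate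
6 | 4-(4-bromophenoxy)-3,5-dimethoxyphenyl formate (not isolated) | COc1cc(OC=O)cc(OC)c1Oc1ccc(Br)cc1 | intermediate
7 | 4-(4-bromophenoxy)-3,5-dimethoxyphenol | COc1cc(O)cc(OC)c1Oc1ccc(Br)cc1 | intermediate
8 | difluoroboron chelate of ketone 9 (not isolated) | CC1=[O+][B-](F)(F)Oc2cc(OC)c(Oc3ccc(Br)cc3)c(OC)c12 | intermediate
9 | 1-[3-(4-bromophenoxy)-6-hydroxy-2,4-dimethoxyphenyl]ethanone | CC(=O)c1c(O)cc(OC)c(Oc2ccc(Br)cc2)c1OC | intermediate
10 | 1-[3-(4-bromophenoxy)-2,4-dimethoxy-6-(methoxymethoxy)phenyl]ethanone | CC(=O)c1c(OCOC)cc(OC)c(Oc2ccc(Br)cc2)c1OC | intermediate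
11 | ethynyltrimethylsilane | C#C[Si](C)(C)C | starting material
12 | 1-[2,4-dimethoxy-6-(methoxymethoxy)-3-{4-[(trimethylsilyl)ethynyl]phenoxy}phenyl]ethanone (not isolated) | CC(=O)c1c(OCOC)cc(OC)c(Oc2ccc(C#C[Si](C)(C)C)cc2)c1OC | intermediate
13 | 1-[3-(4-ethynylphenoxy)-2,4-dimethoxy-6-(methoxymethoxy)phenyl]ethanone | CC(=O)c1c(OCOC)cc(OC)c(Oc2ccc(C#C)cc2)c1OC | intermediate
14 | carbon monoxide | [C-]#[O+] | starting material
15 | 3-{4-[3-acetyl-2,6-dimethoxy-4-(methoxymethoxy)phenoxy]phenyl}-1-[2,4-bis(benzyloxy)-6-hydroxyphenyl]prop-2-yn-1-one (not isolated) | CC(=O)c1c(OCOC)cc(OC)c(Oc2ccc(C#CC(=O)c3c(O)cc(OCc4ccccc4)cc3OCc3ccccc3)cc2)c1OC | intermediate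
16 | 3-{4-[3-acetyl-2,6-dimethoxy-4-(methoxymethoxy)phenoxy]phenyl}-1-[2,4-bis(benzyloxy)-6-hydroxyphenyl]-3-(diethylamino)prop-2-en-1-one (not isolated, alkene geometry not defined) | CC(=O)c1c(OCOC)cc(OC)c(Oc2ccc(C(=CC(=O)c3c(O)cc(OCc4ccccc4)cc3OCc3ccccc3)N(CC)CC)cc2)c1OC | intermediate
17 | 1-[3-{4-[5,7-bis(benzyloxy)-4-oxo-4H-chromen-2-yl]phenoxy}-2,4-dimethoxy-6-(methoxymethoxy)phenyl]ethanone | CC(=O)c1c(OCOC)cc(OC)c(Oc2ccc(-c3cc(=O)c4c(OCc5ccccc5)cc(OCc5ccccc5)cc4o3)cc2)c1OC | intermediate
18 | (E)-1-[3-{4-[5,7-bis(benzyloxy)-4-oxo-4H-chromen-2-yl]phenoxy}-2,4-dimethoxy-6-(methoxymethoxy)phenyl]-3-(dimethylamino)prop-2-en-1-one (not isolated) | CN(C)/C=C/C(=O)c1c(OCOC)cc(OC)c(Oc2ccc(-c3cc(=O)c4c(OCc5ccccc5)cc(OCc5ccccc5)cc4o3)cc2)c1OC | intermediate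
19 | (E)-1-[3-{4-[5,7-bis(benzyloxy)-4-oxo-4H-chromen-2-yl]phenoxy}-6-hydroxy-2,4-dimethoxyphenyl]-3-(dimethylamino)prop-2-en-1-one (not isolated) | CN(C)/C=C/C(=O)c1c(O)cc(OC)c(Oc2ccc(-c3cc(=O)c4c(OCc5ccccc5)cc(OCc5ccccc5)cc4o3)cc2)c1OC | intermediate
20 | 5,7-bis(benzyloxy)-2-{4-[(5,7-dimethoxy-4-oxo-4H-chromen-6-yl)oxy]phenyl}-4H-chromen-4-one | COc1cc2occc(=O)c2c(OC)c1Oc1ccc(-c2cc(=O)c3c(OCc4ccccc4)cc(OCc4ccccc4)cc3o2)cc1 | intermediate
21 | 4-(benzyloxy)phenylboronic acid | OB(O)c1ccc(OCc2ccccc2)cc1 | starting material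
22 | (2S)-2-[4-(benzyloxy)phenyl]-6-{4-[5,7-bis(benzyloxy)-4-oxo-4H-chromen-2-yl]phenoxy}-5,7-dimethoxy-2,3-dihydro-4H-chromen-4-one | COc1cc2c(c(OC)c1Oc1ccc(-c3cc(=O)c4c(OCc5ccccc5)cc(OCc5ccccc5)cc4o3)cc1)C(=O)C[C@@H](c1ccc(OCc3ccccc3)cc1)O2 | intermediate
23 | (2S)-6-[4-(5,7-dihydroxy-4-oxo-4H-chromen-2-yl)phenoxy]-5-hydroxy-2-(4-hydroxyphenyl)-7-methoxy-2,3-dihydro-4H-chromen-4-one | COc1cc2c(c(O)c1Oc1ccc(-c3cc(=O)c4c(O)cc(O)cc4o3)cc1)C(=O)C[C@@H](c1ccc(O)cc1)O2 | target

Total step count: 10 steps.
Longest linear sequence: 9 steps (steps 2 to 10, from syringaldehyde); step 1 supplies the second partner of the convergent step 7.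

Steps most likely to fail

Step 7. Diethylamine may intercept the aroylpalladium intermediate (aminocarbonylation), or slow oxidative addition into the hindered, electron-rich C–I bond may let non-carbonylative coupling and furan-type closure compete. The fallback divides the cascade and sets out from 2 and 13. Acetylation of 2 (Ac2O, pyridine) should give 3,5-bis(benzyloxy)-2-iodophenyl acetate F1. Carbonylative Sonogashira coupling of F1 with 13 under PdCl2(PPh3)2, Et3N and CO (1 bar) in THF at 40 °C uses a tertiary amine that cannot consume the acyl palladium and a masked phenol that cannot cyclise. It should give the isolable ynone 2-(3-{4-[3-acetyl-2,6-dimethoxy-4-(methoxymethoxy)phenoxy]phenyl}prop-2-ynoyl)-3,5-bis(benzyloxy)phenyl acetate F2. Treatment of F2 with Et2NH in MeOH/THF at room temperature then removes the acetate, adds to the ynone and closes the pyranone, returning to the route at 17.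

Step 9. Carbopalladation of the electron-rich, peri-substituted chromone may be so slow that protodeboronation of the boronic acid outruns addition, or facial discrimination may be insufficient. The fallback sets out from 17 and abandons the chromone. Claisen–Schmidt condensation of 17 with 4-(benzyloxy)benzaldehyde (KOH, EtOH/THF, rt) should give the chalcone (E)-1-[3-{4-[5,7-bis(benzyloxy)-4-oxo-4H-chromen-2-yl]phenoxy}-2,4-dimethoxy-6-(methoxymethoxy)phenyl]-3-[4-(benzyloxy)phenyl]prop-2-en-1-one F3. HCl in MeOH at 50 °C followed by NaOAc in refluxing EtOH removes the MOM group and closes the ring by oxa-Michael addition to racemic 2-[4-(benzyloxy)phenyl]-6-{4-[5,7-bis(benzyloxy)-4-oxo-4H-chromen-2-yl]phenoxy}-5,7-dimethoxy-2,3-dihydro-4H-chromen-4-one F4. Preparative chromatography of F4 on a chiral polysaccharide phase gives the (2S)-enantiomer, which is 22, and the unwanted enantiomer can be re-equilibrated through the chalcone with base and recycled.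

Step 10. Configuration at C2 may erode through Lewis-acid-promoted opening of the flavanone ring to the chalcone and re-closure, or the 7-methyl ether may be cleaved as well. The fallback sets out from 20 and moves the chelation-directed dealkylation ahead of the stereocentre. MgI2·OEt2 in THF at 60 °C should cleave only the two ethers peri to a carbonyl, giving 7-(benzyloxy)-5-hydroxy-2-{4-[(5-hydroxy-7-methoxy-4-oxo-4H-chromen-6-yl)oxy]phenyl}-4H-chromen-4-one F5. The aryl addition of step 9 with 21 on F5 (hydrogen-bonded phenols are compatible with the aqueous cationic palladium system) should give (2S)-2-[4-(benzyloxy)phenyl]-6-{4-[7-(benzyloxy)-5-hydroxy-4-oxo-4H-chromen-2-yl]phenoxy}-5-hydroxy-7-methoxy-2,3-dihydro-4H-chromen-4-one F6. Neutral hydrogenolysis of F6 (H2, 1 bar, Pd/C, EtOAc/MeOH, rt) then removes the two remaining benzyl groups and arrives at 23 without exposing the stereocentre to a Lewis acid.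

Further compounds
F1 | step 7 | 3,5-bis(benzyloxy)-2-iodophenyl acetate | CC(=O)Oc1cc(OCc2ccccc2)cc(OCc2ccccc2)c1I
F2 | step 7 | 2-(3-{4-[3-acetyl-2,6-dimethoxy-4-(methoxymethoxy)phenoxy]phenyl}prop-2-ynoyl)-3,5-bis(benzyloxy)phenyl acetate | CC(=O)Oc1cc(OCc2ccccc2)cc(OCc2ccccc2)c1C(=O)C#Cc1ccc(Oc2c(OC)cc(OCOC)c(C(C)=O)c2OC)cc1
F3 | step 9 | (E)-1-[3-{4-[5,7-bis(benzyloxy)-4-oxo-4H-chromen-2-yl]phenoxy}-2,4-dimethoxy-6-(methoxymethoxy)phenyl]-3-[4-(benzyloxy)phenyl]prop-2-en-1-one | COCOc1cc(OC)c(Oc2ccc(-c3cc(=O)c4c(OCc5ccccc5)cc(OCc5ccccc5)cc4o3)cc2)c(OC)c1C(=O)/C=C/c1ccc(OCc2ccccc2)cc1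
F4 | step 9 | racemic 2-[4-(benzyloxy)phenyl]-6-{4-[5,7-bis(benzyloxy)-4-oxo-4H-chromen-2-yl]phenoxy}-5,7-dimethoxy-2,3-dihydro-4H-chromen-4-one | COc1cc2c(c(OC)c1Oc1ccc(-c3cc(=O)c4c(OCc5ccccc5)cc(OCc5ccccc5)cc4o3)cc1)C(=O)CC(c1ccc(OCc3ccccc3)cc1)O2
F5 | step 10 | 7-(benzyloxy)-5-hydroxy-2-{4-[(5-hydroxy-7-methoxy-4-oxo-4H-chromen-6-yl)oxy]phenyl}-4H-chromen-4-one | COc1cc2occc(=O)c2c(O)c1Oc1ccc(-c2cc(=O)c3c(O)cc(OCc4ccccc4)cc3o2)cc1
F6 | step 10 | (2S)-2-[4-(benzyloxy)phenyl]-6-{4-[7-(benzyloxy)-5-hydroxy-4-oxo-4H-chromen-2-yl]phenoxy}-5-hydroxy-7-methoxy-2,3-dihydro-4H-chromen-4-one | COc1cc2c(c(O)c1Oc1ccc(-c3cc(=O)c4c(O)cc(OCc5ccccc5)cc4o3)cc1)C(=O)C[C@@H](c1ccc(OCc3ccccc3)cc1)O2
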